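## Retrosynthetic overview

1. The target is PGE3 1,15-lactone 11-acetate: a cyclopentanone (C8–C12) fused to a 13-membered lactone (ring atoms O, C1–C8, C12–C15). The endgame is 11-OTES → 11-OH → 11-OAc.
2. The key disconnection is C14–C15 inside the macrolactone. The enabling feature is that C15 is both the alkoxy carbon of the lactone (bonded to the ring oxygen that carries the C1 acyl group) and allylic to C13=C14, i.e. an aldehyde-level carbon between O and an sp2 carbon. C15 is therefore bought as the carbonyl carbon of (Z)-hex-3-enal. The C1 acyl chloride turns it into a 1-chloroalkyl ester (tether and radical precursor at once), and a nickel-catalysed asymmetric reductive coupling joins it to a C14 vinyl iodide, uniting two electrophilic carbons, closing the ring and setting 15S.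
3. The seco acid (C1–C14, iodide on C14, ketone at C9) comes from (−)-Corey lactone diol: selective Swern oxidation of its bis-TES ether, Takai iodo-olefination (13E), DIBAL-H, Z-selective Wittig (5Z), Dess–Martin oxidation.
4. Ring order: the cyclopentane is purchased with C8, C9, C11 and C12 in place; the macrolactone is the only ring made (step 7); the 17Z olefin arrives with the aldehyde.

Key step: step 7

Assumption: the sense of induction of a nickel–bis(oxazoline) catalyst in a macrocyclic radical capture cannot be predicted, so whichever ligand antipode proves matched for 15S is used. (Z)-Hex-3-enal is taken as commercial and distilled before use.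

## Route

Step 1
Reactants: 1 (−)-Corey lactone diol, (3aR,4S,5R,6aS)-5-hydroxy-4-(hydroxymethyl)hexahydro-2H-cyclopenta[b]furan-2-one
Product: 2 bis(triethylsilyl) ether of 1
Conditions: TESCl (2.4 eq), imidazole, DMF, 0 °C → rt
Reagents that add atoms: chlorotriethylsilane, CC[Si](Cl)(CC)CC
Why: Silylation of both hydroxyls (substitution at silicon, imidazole as base) should be clean and touches no stereocentre.

Step 2
Reactants: 2 bis(triethylsilyl) ether
Product: 3 (3aR,4R,5R,6aS)-2-oxo-5-(triethylsilyloxy)hexahydro-2H-cyclopenta[b]furan-4-carbaldehyde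
Conditions: (COCl)2, DMSO, CH2Cl2, −78 → −30 °C; Et3N, −78 → 0 °C
Reagents that add atoms: none
Why: Under Swern conditions the unhindered primary TES ether should be cleaved by the chlorosulfonium salt and oxidised directly to the aldehyde while the secondary TES ether stays; C12 keeps its all-trans (thermodynamic) configuration.

Step 3
Reactants: 3 aldehyde
Product: 4 (3aR,4S,5R,6aS)-4-[(E)-2-iodoethenyl]-5-(triethylsilyloxy)hexahydro-2H-cyclopenta[b]furan-2-one
Conditions: CrCl2, CHI3, THF/1,4-dioxane, 0 °C → rt
Reagents that add atoms: iodoform, IC(I)I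
Why: Takai olefination: the gem-dichromium species made from CHI3 and divalent chromium adds to the aldehyde and anti-eliminates to the (E)-iodoalkene, and the non-basic medium should spare the β-silyloxy group and the lactone.

Step 4
Reactants: 4 vinyl iodide lactone
Product: 5 (3aR,4S,5R,6aS)-4-[(E)-2-iodoethenyl]-5-(triethylsilyloxy)hexahydro-2H-cyclopenta[b]furan-2-ol (lactol, both anomers)
Conditions: iBu2AlH (1.1 eq), CH2Cl2, −78 °C; aq. potassium sodium tartrate
Reagents that add atoms: none
Why: Partial reduction of the γ-lactone stops at the tetrahedral aluminate at −78 °C and should give the lactol; vinyl iodide and silyl ether are inert.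

Step 5
Reactants: 5 lactol; 6 (4-carboxybutyl)triphenylphosphonium bromide
Product: 8 (5Z)-7-[(1R,2S,3R,5S)-5-hydroxy-2-[(E)-2-iodoethenyl]-3-(triethylsilyloxy)cyclopentyl]hept-5-enoic acid, via carboxylate ylide 7 (not isolated)
Conditions: 6, KOtBu, THF, 0 °C; then 5, 0 °C → rt; pH 5 buffer work-up
Reagents that add atoms: none
Why: Wittig olefination of the open hydroxy-aldehyde form with the non-stabilised ylide should give the 5Z olefin under kinetic control, as in the classical prostaglandin α-chain installation; the ylide is not expected to dehydrohalogenate the (E)-vinyl iodide at 0 °C.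

Step 6
Reactants: 8 hydroxy acid
Product: 9 (5Z)-7-[(1R,2S,3R)-2-[(E)-2-iodoethenyl]-5-oxo-3-(triethylsilyloxy)cyclopentyl]hept-5-enoic acid
Conditions: Dess–Martin periodinane, CH2Cl2, 0 °C → rt
Reagents that add atoms: none
Why: Dess–Martin oxidation should convert the only free hydroxyl (C9) into the ketone without base, so the β-silyloxy group does not eliminate and C8 stays trans to C12.

Step 7
Reactants: 9 keto acid; 10 (Z)-hex-3-enal
Product: 13 PGE3 1,15-lactone 11-triethylsilyl ether (8R,11R,12R,15S; 5Z,13E,17Z), via acyl chloride 11 (not isolated), via 1-chloroalkyl ester 12 (not isolated)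
Conditions: (i) Me2C=C(Cl)NMe2 (1.05 eq), CH2Cl2, 0 °C → rt; (ii) 10, ZnCl2 (5 mol%), CH2Cl2, −20 → 0 °C, then solvent change to THF; (iii) syringe-pump addition to NiBr2(dme) (20 mol%), the enantiomer of 2,2'-isopropylidenebis(4-phenyl-2-oxazoline) (24 mol%) that gives 15S, Mn powder, DMA/THF, ca. 2 mM, 0 °C → rt
Reagents that add atoms: none
Why: Proposed new method: the α-chloroenamine gives acyl chloride 11 under neutral conditions and ZnCl2 catalyses its addition across the C=O of 10 (the classical 1-chloroalkyl ester synthesis), so C15 is tethered to C1 through the future lactone oxygen and activated at once; zerovalent nickel then inserts into the C14–I bond, a monovalent nickel species abstracts chlorine from C15 to give an oxygen-stabilised secondary radical, the vinylnickel centre captures it, reductive elimination from trivalent nickel forms C14–C15, and Mn returns the catalyst to the zerovalent state. The closest known reaction types are the nickel-catalysed enantioconvergent couplings of racemic 1-haloalkyl esters (made from an aldehyde and an acyl halide) with organozinc or olefin/hydrosilane partners, the nickel-catalysed asymmetric reductive coupling of vinyl halides with activated alkyl halides, and the Nozaki–Hiyama–Kishi macrocyclisation; none has been run as a ring closure on a 1-haloalkyl ester. The one ring closed is the 13-membered lactone (O, C1–C8, C12–C15), closed end-to-end at an sp2–sp3 bond by macrocyclising cross-electrophile coupling through a nickelacycle one atom larger that contracts on reductive elimination. The only new stereocentre, C15, arises from a planar radical, so both C15 epimers of 12 converge and the 15S configuration is fixed by the chiral bis(oxazoline) on nickel during radical capture and reductive elimination (catalyst control). The step needs cross- over homo-coupling, ring closure over oligomerisation and retention of three olefin geometries: the sp2 C–I bond reacts only by two-electron oxidative addition and the sp3 C–Cl bond only by halogen abstraction, which enforces the C14/C15 pairing; slow addition at high dilution, the 5Z olefin and the vicinal side chains on the five-membered ring keep the two ends within reach; and the vinylnickel intermediate is configurationally stable, so 13E is retained. The C9 ketone, the TES ether and both Z olefins are expected to be inert to Mn and low-valent nickel under these conditions.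

Step 8
Reactants: 13 macrolactone silyl ether
Product: 14 PGE3 1,15-lactone (8R,11R,12R,15S; 5Z,13E,17Z)
Conditions: HF·pyridine, THF/pyridine, 0 °C
Reagents that add atoms: none
Why: Buffered fluoride cleavage of the secondary TES ether is the standard unmasking of 11-silyl PGE derivatives and should leave the β-hydroxy ketone, the lactone and the olefins intact.

Step 9
Reactants: 14 PGE3 1,15-lactone
Product: 15 PGE3 1,15-lactone 11-acetate (target)
Conditions: Ac2O, pyridine, CH2Cl2, 0 °C
Reagents that add atoms: acetic anhydride, CC(=O)OC(C)=O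
Why: Acylation of the C11 alcohol with Ac2O/pyridine proceeds with retention at C11; kept cold and short, it should outrun E1cB loss of acetate from the β-acetoxy ketone.

## Compound list

1 | (−)-Corey lactone diol, (3aR,4S,5R,6aS)-5-hydroxy-4-(hydroxymethyl)hexahydro-2H-cyclopenta[b]furan-2-one | OC[C@H]1[C@H](O)C[C@@H]2OC(=O)C[C@H]12 | starting material
2 | (3aR,4S,5R,6aS)-5-(triethylsilyloxy)-4-[(triethylsilyloxy)methyl]hexahydro-2H-cyclopenta[b]furan-2-one | CC[Si](CC)(CC)OC[C@H]1[C@H](O[Si](CC)(CC)CC)C[C@@H]2OC(=O)C[C@H]12 | intermediate
3 | (3aR,4R,5R,6aS)-2-oxo-5-(triethylsilyloxy)hexahydro-2H-cyclopenta[b]furan-4-carbaldehyde | O=C[C@H]1[C@H](O[Si](CC)(CC)CC)C[C@@H]2OC(=O)C[C@H]12 | intermediate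
4 | (3aR,4S,5R,6aS)-4-[(E)-2-iodoethenyl]-5-(triethylsilyloxy)hexahydro-2H-cyclopenta[b]furan-2-one | I/C=C/[C@H]1[C@H](O[Si](CC)(CC)CC)C[C@@H]2OC(=O)C[C@H]12 | intermediate
5 | lactol of 4 (2-ol, both anomers) | I/C=C/[C@H]1[C@H](O[Si](CC)(CC)CC)C[C@@H]2OC(O)C[C@H]12 | intermediate
6 | (4-carboxybutyl)triphenylphosphonium bromide | OC(=O)CCCC[P+](c1ccccc1)(c1ccccc1)c1ccccc1.[Br-] | starting material
7 | potassium 5-(triphenylphosphoranylidene)pentanoate (ylide, not isolated) | [K+].[O-]C(=O)CCCC=P(c1ccccc1)(c1ccccc1)c1ccccc1 | intermediate
8 | (5Z)-7-[(1R,2S,3R,5S)-5-hydroxy-2-[(E)-2-iodoethenyl]-3-(triethylsilyloxy)cyclopentyl]hept-5-enoic acid | I/C=C/[C@H]1[C@H](O[Si](CC)(CC)CC)C[C@H](O)[C@@H]1C/C=C\CCCC(=O)O | intermediate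
9 | (5Z)-7-[(1R,2S,3R)-2-[(E)-2-iodoethenyl]-5-oxo-3-(triethylsilyloxy)cyclopentyl]hept-5-enoic acid | I/C=C/[C@H]1[C@H](O[Si](CC)(CC)CC)CC(=O)[C@@H]1C/C=C\CCCC(=O)O | intermediate
10 | (Z)-hex-3-enal | CC/C=C\CC=O | starting material
11 | acyl chloride of 9 (not isolated) | I/C=C/[C@H]1[C@H](O[Si](CC)(CC)CC)CC(=O)[C@@H]1C/C=C\CCCC(Cl)=O | intermediate
12 | (3Z)-1-chlorohex-3-en-1-yl ester of 9 (both C15 epimers, not isolated) | I/C=C/[C@H]1[C@H](O[Si](CC)(CC)CC)CC(=O)[C@@H]1C/C=C\CCCC(=O)OC(Cl)C/C=C\CC | intermediate
13 | PGE3 1,15-lactone 11-triethylsilyl ether | CC/C=C\C[C@H]1/C=C/[C@H]2[C@H](O[Si](CC)(CC)CC)CC(=O)[C@@H]2C/C=C\CCCC(=O)O1 | intermediate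
14 | PGE3 1,15-lactone | CC/C=C\C[C@H]1/C=C/[C@H]2[C@H](O)CC(=O)[C@@H]2C/C=C\CCCC(=O)O1 | intermediate
15 | PGE3 1,15-lactone 11-acetate | CC/C=C\C[C@H]1/C=C/[C@H]2[C@H](OC(C)=O)CC(=O)[C@@H]2C/C=C\CCCC(=O)O1 | target

## Step count and risks

Total steps: 9. Longest linear sequence: 9 steps (1 → 15).

**Step 7 (Proposed new method).** Several processes could defeat it:
- oligomerisation, or simple reduction of the C–I or C–Cl bond, outrunning ring closure;
- weak facial control at C15 if catalyst and ring conformation are mismatched;
- scrambling of the 17Z olefin or a 1,2-vinyl shift through reversible 3-exo closure of the homoallylic C15 radical, and β-hydride loss from the alkylnickel species;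
- in stage (ii), migration of the β,γ-olefin of the aldehyde into conjugation before insertion.

The fallback uses known chemistry, sets out from 9 and comes back at 13. The acid is masked as the methyl ester F1 (TMSCHN2, MeOH/toluene, 0 °C). The vinyl iodide is joined to 10 by an intermolecular Nozaki–Hiyama–Kishi reaction (CrCl2, NiCl2 cat., DMSO/THF, rt), in which the aldehyde should react in preference to the C9 ketone and the ester. This should give the (15S)-allylic alcohol, PGE3 methyl ester 11-triethylsilyl ether F2, and its (15R)-epimer F3, to be separated by chromatography. Pig liver esterase (pH 7 phosphate buffer/acetone) should free the seco acids without base: PGE3 11-triethylsilyl ether F4 from F2 and its 15-epimer F5 from F3. F4 is lactonised with retention through the mixed 2,4,6-trichlorobenzoic anhydride F6 (2,4,6-trichlorobenzoyl chloride, Et3N; then DMAP, toluene, high dilution; Yamaguchi macrolactonisation). F5 is lactonised with inversion at C15 (PPh3, DIAD, toluene, high dilution; Mitsunobu macrolactonisation). Both epimers thus converge on 13. Here C14–C15 is made by a polar organochromium addition, which avoids the radical at C15, and the ring is closed at O–C1.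

**Step 9.** Base-promoted β-elimination of the newly formed acetate (or of the hydroxyl) could give the cyclopentenone. The fallback changes the approach from base-mediated chemical acylation to biocatalytic acyl transfer. It sets out from 14 and comes back at 15: immobilised Candida antarctica lipase B with vinyl acetate in tert-butyl methyl ether at 30 °C, a neutral medium with no amine present. No new compound arises.

**Step 3.** The olefination could lose E selectivity, and the β-silyloxy aldehyde could eliminate or decompose on the Lewis-acidic chromium salts. The fallback sets out from 3 and comes back at 4. Ohira–Bestmann homologation (dimethyl (1-diazo-2-oxopropyl)phosphonate, K2CO3, MeOH, 0 °C) should give the 4-ethynyl lactone F7. Palladium-catalysed syn-hydrostannation (Bu3SnH, PdCl2(PPh3)2 cat., THF, 0 °C) should give the (E)-vinylstannane F8. Iododestannylation (I2, CH2Cl2, 0 °C) proceeds with retention and gives 4.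

## Further compounds

F1 | step 7 | methyl (5Z)-7-[(1R,2S,3R)-2-[(E)-2-iodoethenyl]-5-oxo-3-(triethylsilyloxy)cyclopentyl]hept-5-enoate | I/C=C/[C@H]1[C@H](O[Si](CC)(CC)CC)CC(=O)[C@@H]1C/C=C\CCCC(=O)OC
F2 | step 7 | PGE3 methyl ester 11-triethylsilyl ether (15S) | CC/C=C\C[C@H](O)/C=C/[C@H]1[C@H](O[Si](CC)(CC)CC)CC(=O)[C@@H]1C/C=C\CCCC(=O)OC
F3 | step 7 | 15-epi-PGE3 methyl ester 11-triethylsilyl ether (15R) | CC/C=C\C[C@@H](O)/C=C/[C@H]1[C@H](O[Si](CC)(CC)CC)CC(=O)[C@@H]1C/C=C\CCCC(=O)OC
F4 | step 7 | PGE3 11-triethylsilyl ether (15S seco acid) | CC/C=C\C[C@H](O)/C=C/[C@H]1[C@H](O[Si](CC)(CC)CC)CC(=O)[C@@H]1C/C=C\CCCC(=O)O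
F5 | step 7 | 15-epi-PGE3 11-triethylsilyl ether (15R seco acid) | CC/C=C\C[C@@H](O)/C=C/[C@H]1[C@H](O[Si](CC)(CC)CC)CC(=O)[C@@H]1C/C=C\CCCC(=O)O
F6 | step 7 | mixed 2,4,6-trichlorobenzoic anhydride of F4 (not isolated) | CC/C=C\C[C@H](O)/C=C/[C@H]1[C@H](O[Si](CC)(CC)CC)CC(=O)[C@@H]1C/C=C\CCCC(=O)OC(=O)c1c(Cl)cc(Cl)cc1Cl
F0 | step 9 | none | none
F7 | step 3 | (3aR,4S,5R,6aS)-4-ethynyl-5-(triethylsilyloxy)hexahydro-2H-cyclopenta[b]furan-2-one | C#C[C@H]1[C@H](O[Si](CC)(CC)CC)C[C@@H]2OC(=O)C[C@H]12
F8 | step 3 | 4-[(E)-2-(tributylstannyl)ethenyl] analogue of 4 (same ring configuration) | CCCC[Sn](CCCC)(CCCC)/C=C/[C@H]1[C@H](O[Si](CC)(CC)CC)C[C@@H]2OC(=O)C[C@H]12
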